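## The problem

Target 17 is an isoflavone (a 3-aryl-4H-chromen-4-one). Ring A carries hydroxyls at C5 and C7 and a prenyl group at C8; ring B carries a hydroxyl at C4' and a 2,2-dimethylpyran fused across C2'–C3' with its oxygen on C2'. There is no stereocentre, so the task is one of regiochemistry and functional-group tolerance. Three placements must be secured: the prenyl group at C8 rather than C6, which on a phloroglucinol nucleus means ring C must close through the oxygen next to the prenyl group; the pyran oxygen ortho, not para, to the C3–C1' bond; and the aryl group on C3 rather than C2. Two electron-rich alkenes are present, the prenyl double bond (flanked by O1 and the C7 oxygen) and the styrene-like chromene double bond. Both cyclise or polymerise in strong protic acid and are lost on hydrogenation or with electrophilic oxidants, so the three phenols must be unveiled at the end without such reagents. The enabling feature is that C3 bears both the C4 carbonyl and ring B, while C2 is a lone CH between C3 and O1. This is the pattern left when the aroyl group of a chalcone epoxide migrates to the benzylic carbon and the former alpha carbon, now a formyl group, is captured by a ring A oxygen.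

## Retrosynthesis

**17 from 16.** The three O–allyl bonds on O5, O7 and O4' are cut last. Allyl is preferred to methyl, benzyl or MOM because it leaves under zerovalent palladium and mild base, with no acid, hydrogen or hard Lewis acid near the prenyl and chromene groups. Tri-O-allyl ether 16 has the full skeleton but no acidic phenol, which simplifies every earlier step. The forward reaction must ionise aryl–O–allyl bonds while leaving the C-bound prenyl group, which has no leaving group, untouched.

**16 from 13.** Ring C is opened at O1–C2 and the C3–C4 bond is cut, returning the aroyl group to the carbon that becomes C2. This gives the racemic trans chalcone epoxide 13. The neighbouring cuts are less attractive here. A C3–C1' cross-coupling needs a metalated chromene and a 3-halochromone made with an electrophilic halogen beside a prenyl group. Adding C2 as a one-carbon unit needs a benzyl aryl ketone of a phloroglucinol, which has no simple C–C bond-forming entry. The chosen cut reduces the problem to an aldol union of two aromatic halves of similar size. In the forward direction the epoxide must open at the benzylic carbon, the acyl group (not hydrogen) must migrate to give aldehyde 14, and ring closure through hemiacetal 15 must use only the oxygen next to the prenyl group. For that reason this oxygen alone is a MOM acetal in 13 and the other two ring A oxygens are allyl ethers.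

**13 from 12, and 12 from 5 and 11.** The two C–O bonds of the epoxide are cut to give E-chalcone 12, and its C(alpha)=C(beta) bond is cut to give methyl ketone 5 and aldehyde 11. A nucleophilic epoxidation is required because 12 holds five other alkenes, all electron-rich, and only the enone accepts hydroperoxide. The condensation is a plain Claisen–Schmidt reaction of a non-enolisable aldehyde; every protecting group in 5 and 11 is base-stable.

**5 from 4, 3, 1 and 2.** The MOM group is removed from O2 to give phenol 4, the two allyl groups from O4 and O6 to give 3, and the C3–prenyl bond is cut to give phloroacetophenone 1 and prenyl bromide 2. Prenylating first uses the symmetry of 1, in which both ring CH positions are equivalent. The protecting groups then follow in order of decreasing reactivity of the hydroxyls: para, then the less hindered ortho, then the chelated hydroxyl between acetyl and prenyl. The second allylation must discriminate between the two ortho hydroxyls; this is the one selectivity of the sequence that rests on sterics and hydrogen bonding.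

**11 from 9 (through 10), and 9 from 7, 8 and 6.** The pyran ring is opened at O–C2 and at the C4a–C4 bond to give aryl propargyl ether 9, which rearranges through allenylphenol 10. The ether C–O bond is cut to give phenol 7 and chloride 8, and the allyl group is removed to give 2,4-dihydroxybenzaldehyde 6. Blocking the more reactive para hydroxyl of 6 first forces the propargyl unit onto the ortho oxygen, whose only free ortho carbon is C3. The pyran oxygen therefore ends ortho to the formyl carbon, as ring B of 17 requires. The thermal step must proceed below the temperature at which the allyl ether would itself rearrange.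

## Roads not taken

**Alternative 1:** Ring B is cut at C1'–C2', C2'–C3' and C4'–C5' and grown on a finished chromone. Irradiation of chromon-3-yl diazo enone A2 gives a vinylketene by photo-Wolff rearrangement; it combines with prenyl siloxyalkyne A3 in a [2+2] addition, and the cyclobutenone opens and electrocyclises to phenol A1.
- Merits: the pattern of ring B (hydroxyl at C2' between the chromone and the prenyl group, silyloxy at C4') is fixed by the polarity of the ketene–ynol ether addition, and the route is convergent.
- Weak points: the chromone is a strong UV chromophore and an enone, so it competes for light and can undergo its own photoreactions. A2 needs formylation, olefination and diazo transfer on a prenylated chromone, whose 8- versus 6-prenyl question is still open. After A1 come an oxidative chromene closure, a desilylation and an acidic removal of two MOM groups beside prenyl and chromene.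
- Comparison: the ring B regiochemistry is as secure as in the chosen plan, but the chosen plan gets the same ring in three thermal and ionic steps from 6. Its end game is one acid-free step where this road needs three. The chosen plan has to accept a Lewis acid step in exchange.

**Alternative 2:** The pyran ring is cut at C3'–C4'' and O–C2'' and made last. Heating the 2'-O-(1,1-dimethylpropargyl) ether A5 in N,N-diethylaniline sets off the [3,3] shift to C3', a 1,5-hydrogen shift and an oxa-6π closure, giving A4.
- Merits: this is the same pericyclic cascade as step 6 and equally regiospecific. The chromene is absent while ring C is built, so it never meets a Lewis acid. On this point the road is safer than the chosen plan.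
- Weak points: the tertiary propargyl group must be placed on a hydroxyl crowded by the chromone at C1'. The cascade runs near 200 °C on a late, valuable intermediate. The two MOM groups of A4 then need acid, with a prenyl group next to the freed C7 hydroxyl, the classic setting for chroman formation.
- Comparison: the chosen plan moves the cascade to a simple benzaldehyde at the start and ends with a palladium deallylation instead of acid. Against the Lewis acid exposure of the chromene it sets a short contact at low temperature.

**Alternative 3:** Ring C is cut at O1–C8a. K2CO3 in DMF turns the hydroxymethylene ketone A7 into its enolate, whose oxygen displaces the fluoride ortho to the ketone to give A6.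
- Merits: the closing position is fixed by the C–F bond, so the 8- versus 6-prenyl question is settled by constitution, and the conditions are basic and harmless to both alkenes. In regiochemical certainty this road is better than the chosen plan, which relies on a protecting-group pattern.
- Weak points: A7 needs a fluorinated, fully substituted ring A that cannot be derived from 1, plus a deoxybenzoin C–C bond and a formylation. The two alkoxy groups conjugated with the ketone weaken its activation of the substitution. The three MOM groups of A6 again call for acid at the end.
- Comparison: the chosen plan answers with commercial 1 and 6, a shorter sequence and an acid-free end game. Its price is one selectivity-dependent protection (step 2), for which a constitutionally controlled fallback is given below.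

Key step: step 9

Remark: 13, 14 and 15 are racemic (15 as a diastereomer mixture); this is immaterial because these centres are erased in step 9 and 17 has no stereocentre.

## Route

**Step 1**
Reactants: 1 2,4,6-trihydroxyacetophenone; 2 prenyl bromide
Product: 3 1-[2,4,6-trihydroxy-3-(3-methylbut-2-en-1-yl)phenyl]ethan-1-one
Conditions: 10% aq KOH, 0 °C to rt
Reagents that add atoms: none
Why: C-alkylation of the ambident phloroglucinol phenoxide; in water the oxygens are hydrogen-bonded and the soft allylic bromide is attacked by ring carbon. The two free ring positions are equivalent, so only one mono-C-prenyl isomer can form, and one equivalent of bromide at 0 °C limits double alkylation.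

**Step 2**
Reactants: 3 1-[2,4,6-trihydroxy-3-(3-methylbut-2-en-1-yl)phenyl]ethan-1-one
Product: 4 1-[4,6-bis(allyloxy)-2-hydroxy-3-(3-methylbut-2-en-1-yl)phenyl]ethan-1-one
Conditions: allyl bromide (2.1 equiv), K2CO3, acetone, 50 °C
Reagents that add atoms: allyl bromide, C=CCBr
Why: Williamson ether synthesis; the para hydroxyl, the only one outside a hydrogen bond, reacts first, and of the two ortho hydroxyls the one flanked only by H-5 is alkylated next. The hydroxyl wedged between acetyl and prenyl stays locked in its chelate, the usual outcome of partial alkylation of 3-alkylphloroacetophenones.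

**Step 3**
Reactants: 4 1-[4,6-bis(allyloxy)-2-hydroxy-3-(3-methylbut-2-en-1-yl)phenyl]ethan-1-one
Product: 5 1-[4,6-bis(allyloxy)-2-(methoxymethoxy)-3-(3-methylbut-2-en-1-yl)phenyl]ethan-1-one
Conditions: NaH, DMF, 0 °C; then MOMCl, 0 °C to rt
Reagents that add atoms: chloromethyl methyl ether, COCCl
Why: NaH in DMF breaks the chelate and the free phenoxide is alkylated by the chloromethyl ether (Williamson-type acetal formation). The MOM acetal is stable to all later basic steps and is the only Lewis-acid-labile group on ring A.

**Step 4**
Reactants: 6 2,4-dihydroxybenzaldehyde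
Product: 7 4-(allyloxy)-2-hydroxybenzaldehyde
Conditions: allyl bromide (1.0 equiv), K2CO3 (1.0 equiv), acetone, rt
Reagents that add atoms: allyl bromide, C=CCBr
Why: Williamson ether synthesis at the more acidic para hydroxyl; the ortho hydroxyl is held by its hydrogen bond to the formyl group and stays free with one equivalent of halide and a weak base.

**Step 5**
Reactants: 7 4-(allyloxy)-2-hydroxybenzaldehyde; 8 3-chloro-3-methylbut-1-yne
Product: 9 4-(allyloxy)-2-[(2-methylbut-3-yn-2-yl)oxy]benzaldehyde
Conditions: DBU, CuCl2·2H2O (cat.), MeCN, 0 °C to rt
Reagents that add atoms: none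
Why: Copper-catalysed propargylic etherification of a phenol with a tertiary propargylic chloride; the copper acetylide ionises to an allenylidene-type electrophile that the phenoxide captures at the tertiary carbon. Electron-poor phenols are the best substrates for this reaction.

**Step 6**
Reactants: 9 4-(allyloxy)-2-[(2-methylbut-3-yn-2-yl)oxy]benzaldehyde
Product: 11 5-(allyloxy)-2,2-dimethyl-2H-chromene-8-carbaldehyde, via allenylphenol 10 (not isolated)
Conditions: xylene, 140 °C
Reagents that add atoms: none
Why: Aromatic propargyl Claisen rearrangement to the only free ortho carbon gives 10 after tautomerisation; a 1,5-hydrogen shift and an oxa-6π electrocyclisation then close the 2,2-dimethylpyran ring. The gem-dimethyl propargyl ether rearranges well below the temperature an aryl allyl ether needs, so the reaction time is extended rather than the temperature raised.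

**Step 7**
Reactants: 5 1-[4,6-bis(allyloxy)-2-(methoxymethoxy)-3-(3-methylbut-2-en-1-yl)phenyl]ethan-1-one; 11 5-(allyloxy)-2,2-dimethyl-2H-chromene-8-carbaldehyde
Product: 12 (E)-1-[4,6-bis(allyloxy)-2-(methoxymethoxy)-3-(3-methylbut-2-en-1-yl)phenyl]-3-[5-(allyloxy)-2,2-dimethyl-2H-chromen-8-yl]prop-2-en-1-one
Conditions: KOH, EtOH–H2O, rt
Reagents that add atoms: none
Why: Claisen–Schmidt condensation; the methyl ketone enolate adds to the non-enolisable aldehyde and E1cB loss of hydroxide gives the conjugated E-enone. MOM, allyl, prenyl and chromene groups are inert to aqueous-alcoholic KOH.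

**Step 8**
Reactants: 12 (E)-1-[4,6-bis(allyloxy)-2-(methoxymethoxy)-3-(3-methylbut-2-en-1-yl)phenyl]-3-[5-(allyloxy)-2,2-dimethyl-2H-chromen-8-yl]prop-2-en-1-one
Product: 13 rac-[(2S,3R)-3-[5-(allyloxy)-2,2-dimethyl-2H-chromen-8-yl]oxiran-2-yl][4,6-bis(allyloxy)-2-(methoxymethoxy)-3-(3-methylbut-2-en-1-yl)phenyl]methanone (trans epoxide)
Conditions: 30% aq H2O2, NaOH, MeOH–THF, 0 °C to rt
Reagents that add atoms: hydrogen peroxide, OO
Why: Weitz–Scheffer epoxidation; hydroperoxide anion adds to the enone beta carbon and the enolate closes onto oxygen. The intermediate enolate can rotate to the less crowded arrangement before closure, so the racemic trans epoxide should result. The isolated electron-rich alkenes do not react with a nucleophilic oxidant.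

**Step 9**
Reactants: 13 rac-[(2S,3R)-3-[5-(allyloxy)-2,2-dimethyl-2H-chromen-8-yl]oxiran-2-yl][4,6-bis(allyloxy)-2-(methoxymethoxy)-3-(3-methylbut-2-en-1-yl)phenyl]methanone
Product: 16 5,7-bis(allyloxy)-3-[5-(allyloxy)-2,2-dimethyl-2H-chromen-8-yl]-8-(3-methylbut-2-en-1-yl)-4H-chromen-4-one, via formyl deoxybenzoin 14 (not isolated), via 2-hydroxyisoflavanone 15 (not isolated)
Conditions: BF3·OEt2 (3 equiv), CH2Cl2, −20 °C to rt; aq NaHCO3
Reagents that add atoms: none
Why: BF3 binds the epoxide oxygen and breaks the benzylic C–O bond, because the cation at the ring B carbon is stabilised by the ortho pyran oxygen and the para allyloxy group; the aroyl group then shifts from the neighbouring carbon (new C3–C4 bond) and that carbon becomes the formyl group of 14. This is the Lewis acid 1,2-acyl shift of chalcone epoxides (a Meinwald-type rearrangement), the known entry to alpha-formyl deoxybenzoins and, from 2'-alkoxy substrates, to isoflavones. In 14 the MOM-bearing oxygen, activated for departure by chelation of boron between it and the ketone, adds to the boron-activated formyl carbon in a 6-exo-trig closure of ring C (new O1–C2 bond). The oxonium ion sheds the methoxymethyl group, which ends as formaldehyde and methanol on work-up, and hemiacetal 15 loses water to give the chromone. All stereocentres of 13, 14 and 15 are erased, so none is set. The step needs acyl rather than hydride migration, which the fully developed benzylic cation and the high migratory aptitude of the acyl group favour. It also needs closure through the oxygen next to the prenyl group, which is secured because only that oxygen carries an acetal that a Lewis acid releases, the other ortho oxygen being an allyl ether. Low temperature and short contact should keep the prenyl, chromene and allyl groups out of cationic side reactions.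

**Step 10**
Reactants: 16 5,7-bis(allyloxy)-3-[5-(allyloxy)-2,2-dimethyl-2H-chromen-8-yl]-8-(3-methylbut-2-en-1-yl)-4H-chromen-4-one
Product: 17 5,7-dihydroxy-3-(5-hydroxy-2,2-dimethyl-2H-chromen-8-yl)-8-(3-methylbut-2-en-1-yl)-4H-chromen-4-one
Conditions: Pd(PPh3)4 (5 mol%), K2CO3, MeOH, rt
Reagents that add atoms: none
Why: Tsuji–Trost-type deallylation; zerovalent palladium ionises each aryl allyl ether to a pi-allyl complex and a phenoxide, and methanol under carbonate traps the allyl unit as its methyl ether. The C-bound prenyl group and the chromene have no leaving group and no acid is present, so both alkenes should survive.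

## Compound list

1 | 2,4,6-trihydroxyacetophenone | CC(=O)c1c(O)cc(O)cc1O | starting material
2 | prenyl bromide (1-bromo-3-methylbut-2-ene) | CC(C)=CCBr | starting material
3 | 1-[2,4,6-trihydroxy-3-(3-methylbut-2-en-1-yl)phenyl]ethan-1-one | CC(=O)c1c(O)cc(O)c(CC=C(C)C)c1O | intermediate
4 | 1-[4,6-bis(allyloxy)-2-hydroxy-3-(3-methylbut-2-en-1-yl)phenyl]ethan-1-one | CC(=O)c1c(OCC=C)cc(OCC=C)c(CC=C(C)C)c1O | intermediate
5 | 1-[4,6-bis(allyloxy)-2-(methoxymethoxy)-3-(3-methylbut-2-en-1-yl)phenyl]ethan-1-one | CC(=O)c1c(OCC=C)cc(OCC=C)c(CC=C(C)C)c1OCOC | intermediate
6 | 2,4-dihydroxybenzaldehyde | O=Cc1ccc(O)cc1O | starting material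
7 | 4-(allyloxy)-2-hydroxybenzaldehyde | O=Cc1ccc(OCC=C)cc1O | intermediate
8 | 3-chloro-3-methylbut-1-yne | CC(C)(Cl)C#C | starting material
9 | 4-(allyloxy)-2-[(2-methylbut-3-yn-2-yl)oxy]benzaldehyde | O=Cc1ccc(OCC=C)cc1OC(C)(C)C#C | intermediate
10 | 4-(allyloxy)-2-hydroxy-3-(3-methylbuta-1,2-dien-1-yl)benzaldehyde | O=Cc1ccc(OCC=C)c(C=C=C(C)C)c1O | intermediate (not isolated)
11 | 5-(allyloxy)-2,2-dimethyl-2H-chromene-8-carbaldehyde | O=Cc1ccc(OCC=C)c2c1OC(C)(C)C=C2 | intermediate
12 | (E)-1-[4,6-bis(allyloxy)-2-(methoxymethoxy)-3-(3-methylbut-2-en-1-yl)phenyl]-3-[5-(allyloxy)-2,2-dimethyl-2H-chromen-8-yl]prop-2-en-1-one | O=C(/C=C/c1ccc(OCC=C)c2c1OC(C)(C)C=C2)c1c(OCOC)c(CC=C(C)C)c(OCC=C)cc1OCC=C | intermediate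
13 | rac-[(2S,3R)-3-[5-(allyloxy)-2,2-dimethyl-2H-chromen-8-yl]oxiran-2-yl][4,6-bis(allyloxy)-2-(methoxymethoxy)-3-(3-methylbut-2-en-1-yl)phenyl]methanone, racemic trans epoxide (one enantiomer drawn) | O=C(c1c(OCOC)c(CC=C(C)C)c(OCC=C)cc1OCC=C)[C@H]1O[C@@H]1c1ccc(OCC=C)c2c1OC(C)(C)C=C2 | intermediate
14 | 3-[4,6-bis(allyloxy)-2-(methoxymethoxy)-3-(3-methylbut-2-en-1-yl)phenyl]-2-[5-(allyloxy)-2,2-dimethyl-2H-chromen-8-yl]-3-oxopropanal, racemic, in equilibrium with its enol | O=CC(c1ccc(OCC=C)c2c1OC(C)(C)C=C2)C(=O)c1c(OCOC)c(CC=C(C)C)c(OCC=C)cc1OCC=C | intermediate (not isolated)
15 | 5,7-bis(allyloxy)-3-[5-(allyloxy)-2,2-dimethyl-2H-chromen-8-yl]-2-hydroxy-8-(3-methylbut-2-en-1-yl)-2,3-dihydro-4H-chromen-4-one, racemic diastereomer mixture | CC(C)=CCc1c(OCC=C)cc(OCC=C)c2c1OC(O)C(c1ccc(OCC=C)c3c1OC(C)(C)C=C3)C2=O | intermediate (not isolated)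
16 | 5,7-bis(allyloxy)-3-[5-(allyloxy)-2,2-dimethyl-2H-chromen-8-yl]-8-(3-methylbut-2-en-1-yl)-4H-chromen-4-one | CC(C)=CCc1c(OCC=C)cc(OCC=C)c2c(=O)c(-c3ccc(OCC=C)c4c3OC(C)(C)C=C4)coc12 | intermediate
17 | 5,7-dihydroxy-3-(5-hydroxy-2,2-dimethyl-2H-chromen-8-yl)-8-(3-methylbut-2-en-1-yl)-4H-chromen-4-one | CC(C)=CCc1c(O)cc(O)c2c(=O)c(-c3ccc(O)c4c3OC(C)(C)C=C4)coc12 | target

## Step count and least certain steps

Total step count: 10. Longest linear sequence: 7 steps (1, 2, 3, 7, 8, 9, 10; the ring B branch 4, 5, 6, 7, 8, 9, 10 is equally long).

**Step 9 (key step).** The likeliest failures are: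
- loss of the formyl group from the beta-keto aldehyde stage before the ring has closed, a deformylation that BF3 promotes on long contact;
- stalling of the sequence because the MOM acetal is not released;
- cationic side reactions: closure of the prenyl chain onto the freed phenol, ring alkylation by the methoxymethyl cation, or a Lewis acid Claisen shift of an allyl ether.

Fallback: the cascade is given up and the two events are separated, each with its own activation. Setting out from 13, a short treatment with BF3·OEt2 at −20 °C and a bicarbonate quench is used only for the acyl shift, and 14 is isolated as its enol. 14 is then treated with a catalytic amount of HCl in methanol–THF at room temperature. Acetal exchange passes the methoxymethyl group to methanol as dimethoxymethane, the phenol adds to the formyl group, and 15 dehydrates to 16, where the route is rejoined. No carbocation is released beside the electron-rich rings. This fallback makes no compound outside the list (entry F0).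

**Step 2.** The risk is poor discrimination between the two hydrogen-bonded ortho hydroxyls in the second allylation, or over-allylation. The MOM group would then be placed on the wrong oxygen in step 3 and ring closure would lead into the 6-prenyl series. Fallback: the position of the prenyl group is fixed by a sigmatropic sequence instead of by sterics. It sets out from 1, bypasses 3 and 4, and returns at 5.
- Mono-allylation of the para hydroxyl of 1 (one equivalent of allyl bromide, K2CO3) gives 1-[4-(allyloxy)-2,6-dihydroxyphenyl]ethan-1-one F1.
- Methoxymethylation of one of its two equivalent ortho hydroxyls gives 1-[4-(allyloxy)-2-hydroxy-6-(methoxymethoxy)phenyl]ethan-1-one F2.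
- O-prenylation of the remaining chelated hydroxyl with 2 and K2CO3 in DMF gives 1-[4-(allyloxy)-2-(methoxymethoxy)-6-[(3-methylbut-2-en-1-yl)oxy]phenyl]ethan-1-one F3.
- Eu(fod)3 in CHCl3 at 60 °C promotes a Claisen shift to the free ortho carbon followed by a Cope shift to the para carbon, the one between the MOM-bearing and allyl-bearing oxygens. This gives 1-[4-(allyloxy)-6-hydroxy-2-(methoxymethoxy)-3-(3-methylbut-2-en-1-yl)phenyl]ethan-1-one F4. The allyl ether does not rearrange at this temperature.
- Allylation of the liberated hydroxyl gives 5.

**Step 8.** The risk is slow conjugate addition of hydroperoxide to an enone that is twisted by the 2',6'-disubstituted ring and deactivated by the electron-rich ring B. Retro-aldol cleavage could compete in the basic medium, and the very electron-rich benzylic epoxide could ring-open during isolation. Fallback: the epoxide is made by C–C bond formation instead of oxidation. Setting out from 5, the lithium enolate (LiHMDS, THF, −78 °C) is chlorinated with p-toluenesulfonyl chloride to give 2-chloro-1-[4,6-bis(allyloxy)-2-(methoxymethoxy)-3-(3-methylbut-2-en-1-yl)phenyl]ethan-1-one F5. A Darzens condensation of F5 with 11 (KOH, EtOH, 0 °C) then gives the trans epoxy ketone 13 directly, where the route is rejoined. Chalcone 12 and the peroxide are not needed.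

**Step 6.** The risk is a competing [3,3] shift of the allyl ether at the temperature of the propargyl rearrangement, which would scramble the substitution of ring B. Fallback: the pyran ring is built without a thermal sigmatropic step. Setting out from 7, condensation with 3-methylbut-2-enal (PhB(OH)2, AcOH, toluene, reflux with water removal) alkylates the only free carbon ortho to the hydroxyl, and the resulting dienone closes by oxa-6π electrocyclisation to 11, where the route is rejoined. No compound outside the list is made (entry F0).

## Further compounds

F0 | step 9 | none | none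
F1 | step 2 | 1-[4-(allyloxy)-2,6-dihydroxyphenyl]ethan-1-one | CC(=O)c1c(O)cc(OCC=C)cc1O
F2 | step 2 | 1-[4-(allyloxy)-2-hydroxy-6-(methoxymethoxy)phenyl]ethan-1-one | CC(=O)c1c(O)cc(OCC=C)cc1OCOC
F3 | step 2 | 1-[4-(allyloxy)-2-(methoxymethoxy)-6-[(3-methylbut-2-en-1-yl)oxy]phenyl]ethan-1-one | CC(=O)c1c(OCC=C(C)C)cc(OCC=C)cc1OCOC
F4 | step 2 | 1-[4-(allyloxy)-6-hydroxy-2-(methoxymethoxy)-3-(3-methylbut-2-en-1-yl)phenyl]ethan-1-one | CC(=O)c1c(O)cc(OCC=C)c(CC=C(C)C)c1OCOC
F5 | step 8 | 2-chloro-1-[4,6-bis(allyloxy)-2-(methoxymethoxy)-3-(3-methylbut-2-en-1-yl)phenyl]ethan-1-one | O=C(CCl)c1c(OCOC)c(CC=C(C)C)c(OCC=C)cc1OCC=C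
F0 | step 6 | none | none
A1 | alternative 1 | 3-[2-hydroxy-3-(3-methylbut-2-en-1-yl)-4-(triisopropylsilyloxy)phenyl]-5,7-bis(methoxymethoxy)-8-(3-methylbut-2-en-1-yl)-4H-chromen-4-one | CC(C)=CCc1c(OCOC)cc(OCOC)c2c(=O)c(-c3ccc(O[Si](C(C)C)(C(C)C)C(C)C)c(CC=C(C)C)c3O)coc12
A2 | alternative 1 | (E)-1-diazo-4-[5,7-bis(methoxymethoxy)-8-(3-methylbut-2-en-1-yl)-4-oxo-4H-chromen-3-yl]but-3-en-2-one | [N-]=[N+]=CC(=O)/C=C/c1coc2c(CC=C(C)C)c(OCOC)cc(OCOC)c2c1=O
A3 | alternative 1 | triisopropyl[(5-methylhex-4-en-1-yn-1-yl)oxy]silane | CC(C)=CCC#CO[Si](C(C)C)(C(C)C)C(C)C
A4 | alternative 2 | 5-hydroxy-7-(methoxymethoxy)-3-[5-(methoxymethoxy)-2,2-dimethyl-2H-chromen-8-yl]-8-(3-methylbut-2-en-1-yl)-4H-chromen-4-one | CC(C)=CCc1c(OCOC)cc(O)c2c(=O)c(-c3ccc(OCOC)c4c3OC(C)(C)C=C4)coc12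
A5 | alternative 2 | 5-hydroxy-7-(methoxymethoxy)-3-[4-(methoxymethoxy)-2-[(2-methylbut-3-yn-2-yl)oxy]phenyl]-8-(3-methylbut-2-en-1-yl)-4H-chromen-4-one | CC(C)=CCc1c(OCOC)cc(O)c2c(=O)c(-c3ccc(OCOC)cc3OC(C)(C)C#C)coc12
A6 | alternative 3 | 5,7-bis(methoxymethoxy)-3-[5-(methoxymethoxy)-2,2-dimethyl-2H-chromen-8-yl]-8-(3-methylbut-2-en-1-yl)-4H-chromen-4-one | CC(C)=CCc1c(OCOC)cc(OCOC)c2c(=O)c(-c3ccc(OCOC)c4c3OC(C)(C)C=C4)coc12
A7 | alternative 3 | 1-[2-fluoro-4,6-bis(methoxymethoxy)-3-(3-methylbut-2-en-1-yl)phenyl]-3-hydroxy-2-[5-(methoxymethoxy)-2,2-dimethyl-2H-chromen-8-yl]prop-2-en-1-one | O=C(c1c(F)c(CC=C(C)C)c(OCOC)cc1OCOC)C(=CO)c1ccc(OCOC)c2c1OC(C)(C)C=C2
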